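Readings and results stem from a simulated flask on assumed constants; the scatter is artificial.

I cannot watch a single catalyst turn, but I can count its turnovers on average, as product formed per catalyst charged.

| flask | substrate | partner | free catalyst | added ligand | temperature | remark | time |
|---|---|---|---|---|---|---|---|
| eta | 0.57 M | 1 equiv | 0.5 mol% | 27 mM | 85 °C | run made earlier |  |
| alpha | 0.57 M | 1 equiv | 0.72 mol% | 27 mM | 96 °C | run made earlier |  |
| beta | 0.57 M | 1 equiv | 1.1 mol% | 27 mM | 85 °C | run made earlier |  |
| east | 0.57 M | 1.00 equiv | 0.4 mol% | 27 mM | 90 °C |  | 20 h |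
| south-east | 0.57 M | 1.00 equiv | 1.5 mol% | 27 mM | 90 °C |  | 12 h |

| run | time / h | product / % | substrate / % |
|---|---|---|---|
| eta | 1.00 | 1 | 97 |
| eta | 3.00 | 6 | 97 |
| eta | 6.00 | 11 | 93 |
| eta | 8.00 | 9 | 87 |
| eta | 12.0 | 18 | 85 |
| alpha | 1.00 | 7 | 96 |
| alpha | 2.00 | 7 | 94 |
| alpha | 3.00 | 8 | 92 |
| alpha | 6.00 | 14 | 85 |
| alpha | 12.0 | 21 | 81 |
| beta | 2.50 | 10 | 89 |
| beta | 5.00 | 16 | 83 |
| beta | 8.00 | 21 | 77 |
| beta | 10.0 | 24 | 76 |
| beta | 12.0 | 27 | 73 |

(readings scatter by 1.5 percentage points)

1. which one finishes higher in amount of product, in percent of the substrate charged ("neither" within 2 percentage points) (east / south-east / neither)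
2. amount of product at the end, in percent of the substrate charged, east
3. amount of product at the end, in percent of the substrate charged, south-east

- what was read earlier has a scatter of 1.5 percentage points, one standard deviation
- steps that have been proposed: substrate + free catalyst <-> catalyst intermediate A; partner + catalyst intermediate B <-> catalyst intermediate C; catalyst intermediate C <-> free catalyst + product; free catalyst + added ligand <-> idle complex; catalyst intermediate A <-> catalyst intermediate B

The first beta reading, 10 % after 2.50 h on 1.1 mol%, gives 3.64 h⁻¹. This count of turnovers per catalyst per hour early in a run is the turnover rate, or turnover frequency. Eta gives 3.67 h⁻¹ at 85 °C and alpha 3.70 h⁻¹ at 96 °C, so within the scatter of these readings I see no temperature effect and make no correction for 90 °C.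

I build the flask up in stages. First I let the catalyst keep turning at this rate, so that the product is rate times loading times time. That gives east 29.1 % and south-east 65.5 %.

Next I let substrate and partner run down together from equal charges, with 1.00 equiv of partner. The rate then follows c(substrate)·c(partner), and the count above, taken as a fraction, becomes count/(1 + count). East falls to 22.5 % and south-east to 39.6 %.

Last comes whatever else slows the flask, which I do not separate into steps. The same count for beta at 12.0 h gives 32.4 %, but the reading is lower, 27 %. Scaling by that ratio, I expect east 18.8 % and south-east 33.0 %.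

The forecast gives east 23 % and south-east 32 %, with south-east higher, and it notes “some slowing from inhibition, reversibility or catalyst loss”. It stands above my east figure and just below my south-east figure, but the order is the same.

The flask gives east 20.2 % and south-east 28.1 %, so south-east finishes higher.

    substrate + free catalyst ⇌ catalyst intermediate A (K = 2.14 M⁻¹, k = 1.85 M⁻¹ min⁻¹, Ea = 62.0 kJ mol⁻¹, ΔH = −3.00 kJ mol⁻¹)
    partner + catalyst intermediate B ⇌ catalyst intermediate C (K = 1.40 M⁻¹, k = 1.60 M⁻¹ min⁻¹, Ea = 86.0 kJ mol⁻¹, ΔH = 7.00 kJ mol⁻¹)
    catalyst intermediate C ⇌ free catalyst + product (K = 1.71 M, k = 14.5 min⁻¹, Ea = 95.0 kJ mol⁻¹, ΔH = −29.0 kJ mol⁻¹)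
    free catalyst + added ligand ⇌ idle complex, settled at all times (K = 20.0 M⁻¹, ΔH = −65.0 kJ mol⁻¹)
    catalyst intermediate A ⇌ catalyst intermediate B (K = 0.225, k = 49.7 min⁻¹, Ea = 89.0 kJ mol⁻¹, ΔH = −74.0 kJ mol⁻¹)
    (constants at 90 °C)

The mean turnover rate over the run is 2.53 h⁻¹ for east and 1.56 h⁻¹ for south-east, both lower than the 3.64 h⁻¹ I read from beta. Left for 200 h, east reaches 31.1 %, and left for 120 h, south-east reaches 31.0 %. At the asked times east stands 11 percentage points lower than that and south-east 2.9 points lower. The neighbour flask is east with 0.97 M of substrate, its equivalents and loadings held. Raising the turnover rate by the substrate ratio squared, as c(substrate)·c(partner) has it, and scaling by the beta ratio as before, I reckon 38.1 %, but that neighbour flask ends lower, at 32.6 %, with 67.1 % of its substrate left.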